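(The numbers in the tables are calculated with constants of no real substance.)

- It is easy to read the shrinking solid substrate as target made, yet by 3.00 min the flask has lost 29.0% of its charge as solid and shows only 9.9% as target.

| setting | grey | flask |
|---|---|---|
| solid substrate | 20 mM | 20 mM |
| reagent | 4 equiv | 4.00 equiv |
| protic impurity | 0.40 mM | 0.400 mM |
| remark | the very flask that is asked about, followed so far |  |
| time |  | 10 min |

grey run (percent of the solid substrate charged)

| time / min | target / % | solid substrate / % |
|---|---|---|
| 0.250 | 0 | 95.2 |
| 0.833 | 1.2 | 89.1 |
| 1.33 | 2.5 | 84.1 |
| 2.00 | 5.3 | 78.5 |
| 3.00 | 9.9 | 71.0 |

(readings scatter by 0.3 percentage points)

- as a solid, counted per litre of solution: solid substrate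
- the numbers in the tables scatter with a standard deviation of 0.3 percentage points
- at the start none of the solid substrate is in solution

- target at 10 min, in percent of the solid substrate charged
- the change that raises the amount of target at 10 min, in percent of the solid substrate charged most ("none" if none brings more than 2 percentage points) (beta / zeta / epsilon / none)
- amount of target at 10 min, in percent of the solid substrate charged, after beta

- beta: doubling the amount of reagent, all else as stated
- zeta: doubling the dissolution coefficient of the solid substrate, all else as stated
- epsilon: doubling the solubility of the solid substrate, all else as stated

- We therefore divide the fraction of the charge gained as target by the fraction lost as solid over the same stretch, so that time drops out, and we call this the capture ratio; from 2.00 min to 3.00 min it reads 0.613.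
- The stretch before reads 0.500, and with a scatter of 0.3 percentage points on each reading these two ratios cannot be told apart.
- The solid's pace is easing, so holding its last pace up to 10 min gives a generous loss of 52.5% of the charge.
- For the bound from below we keep the ratio at its last reading, which amounts to target holding its last pace, and reach 42.1%.
- A ratio of one is no ceiling, since the 19.1% of the charge that is off the solid and not target at 3.00 min can still become target, so for the bound from above we count as target each part of the charge off the solid by 10 min, and reach 81.5%.
- Our own tightest step is a ratio halfway between the last reading and one, which gives 52.3%.
- The forecast gives 47%, within its range of 42% to 52% and inside our bracket, with 70% after beta and epsilon as the best change, since “Epsilon doubles the driving force”.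
- The flask gives 51.2%, and 71.9% after beta; epsilon is best, gaining 28 points against 21 points for beta and 21 points for zeta.

    solid substrate ⇌ dissolved substrate, rate k1*(cs1 - [dissolved substrate]) while solid is left; crystals form when [dissolved substrate] > cs1 (solubility = 10.0 mM, k = 0.230 /min)
    dissolved substrate + reagent → target (k = 4.00 /M/min)
    dissolved substrate + target → side product (k = 1.00 /M/min)
    solid substrate + protic impurity → quenched substrate (k = 1900 /M/min)
    reagent → decomposition product (k = 1.90 × 10⁻⁴ /min)

From 3.00 min to 10 min the capture ratio of this flask comes to 0.863, and at 10.0 min dissolved substrate is made 1.03 times as fast as it is used, close to a quasi-steady state. Part of the reason the flask stands at 51.2% is the low solubility of dissolved substrate, acting together with the length of the run: the run without that solubility limit gives 87.2%, and the flask read at 100 min gives 91.4%. Read at 15 min, the same flask holds solid substrate at 0%, its dissolved substrate falls from 21.8% to 15.4%, and the capture ratio of that last stretch is 1.16.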